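## Structural features

The target is an achiral bibenzyl, C36H34O6, in which benzene ring A and benzene ring B are joined by a CH2–CH2 chain from A5 to B1. Ring A carries OMe at A1, OH at A3 and 4-hydroxybenzyl groups at A4 and A6, so A3–A4–A5–A6–A1 is an unbroken run of five substituted carbons and only A2 bears hydrogen. Ring B carries OH at B3 and a third 4-hydroxybenzyl group at B6, next to the chain. There is no stereocentre and no configurationally stable axis, so no stereocentres stand next to each other and nothing has to be controlled in three dimensions. The fragile elements are the five free phenols (air-sensitive as phenoxides and strongly nucleophilic at their ortho carbons), the three doubly benzylic CH2 groups (easily oxidised, and re-ionised by strong acid), and the single methyl ether, which must survive while five other oxygen substituents are set free. The real difficulty is regiochemical: three identical benzyl groups must be placed on three defined carbons of two electron-rich rings that offer several competing positions, two of them on a crowded ring flanking the chain. The key step exploits the fact that the CH2 carbon on A4 is para to the A1 oxygen, the one on A6 is para to the A3 oxygen and the one on B6 is para to the B3 oxygen, whereas both chain carbons are meta to every oxygen. The three diarylmethane carbons can therefore be carried as methyl groups that one-electron oxidation activates selectively.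

## Logic of the disconnections

14 back to 13. Five O–Si bonds are cut. All five phenols are carried as the same bulky silyl ether, so one fluoride treatment ends the synthesis without touching the A1 methyl ether or the diarylmethane carbons. The gain is that no acidic or easily oxidised OH is present in any earlier step. The forward step only has to keep the liberated phenoxides away from air, which an acetic acid buffer does.

13 back to 9 and three molecules of 11, through 12. The three CH2–aryl bonds at the carbons on A4, A6 and B6 are cut, each between the CH2 and the para carbon of an oxygenated phenyl ring. The cut is placed there because each of these carbons is para to an oxygen of the core and can be made electrophilic by removing two electrons and a proton from a methyl group. The gain is large: a hexa-aryl framework falls back to a trimethyl bibenzyl and a protected phenol that is used three times. The forward step must meet three demands. Three successive two-electron oxidations must each stop at the ether level. The chain CH2 groups must stay untouched. The cations must meet 11 and not an arene carbon of the core. These demands are answered by running the oxidation to 12 before 11 or any diarylmethane is present, and by keeping the bulky silyl groups on A3 and B3, which wall in A2, B2 and B4.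

9 back to 5 and 7, through 8. The B1–CH2 bond of the chain is cut. Both chain carbons then come from the vinyl group of 5, whose terminal carbon becomes the nucleophile after hydroboration, and ring B becomes a plain aryl bromide. The gain is two fragments of similar size and a direct sp3–sp2 union, with no alkene or alkyne to hydrogenate afterwards. The forward step needs terminal hydroboration and an alkyl transfer that outruns β-hydride elimination.

5 back to 4. The C=C bond of the vinyl group is cut to the formyl group. Carbon A5 carries its side-chain carbon at the aldehyde level from the first compound onwards, so no redox adjustment is needed on the crowded ring. The forward step needs an ylide small enough to reach a carbonyl flanked by two methyl groups.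

4 back to 3, 2 and 1. The two aryl–CH3 bonds on A4 and A6 are cut to C–Br bonds, these to C–H bonds, and the A3 O–Si bond to the free phenol. The two carbons flanking the formyl group of 2 are each para to one oxygen and ortho to the other, the same relationship the key step uses later, so electrophilic bromination should find them. The gain is that 1 already holds the OMe/OH differentiation and the side-chain carbon. The forward steps need the second bromine to enter beside the formyl group and not at A2, and two methyl transfers at hindered positions.

7 back to 6, and 11 back to 10. One O–Si bond is cut in each case; both are simple protections of purchasable phenols.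

## Other disconnections considered

Alternative 1: The cut runs through the A5–Cα bond and the bond from A6 to its benzylic carbon, both made on an A5–A6 aryne.
- **Forward step.** CsF would release the aryne from the silyl triflate A2 (2-{[4-(benzyloxy)phenyl]methyl}-3,5-dimethoxy-6-(trimethylsilyl)phenyl trifluoromethanesulfonate). The enolate carbon of the β-keto ester A3 (methyl 3-[4-(benzyloxy)phenyl]-3-oxopropanoate) would add at A5, away from the A1 methoxy group. The A6 aryl anion would then take over the aroyl group through a four-membered alkoxide, giving A1 (methyl 2-[2-(4-benzyloxybenzoyl)-6-(4-benzyloxybenzyl)-3,5-dimethoxyphenyl]acetate).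
- **In favour.** Two adjacent C–C bonds form on a crowded ring in one mild step, the methoxy group steers the regiochemistry, and the reaction class is established. On precedent this alternative is better than the chosen plan. The aroyl carbonyl of A1 would also distinguish the two methoxy groups through chelation-assisted dealkylation.
- **Against.** The step serves ring A only. The A4 benzyl group must already sit on A2, which costs several steps, and ring B with its own benzyl group must be built separately. After A1, the diaryl ketone must be deoxygenated, the ester carbon must become the chain carbon bonded to B1, and one methoxy group must be cleaved. The boron halides used for that cleavage also attack benzyl ethers, so the protecting groups would need redesign.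
- **Comparison.** On structure it creates two of the bonds around ring A, where the chosen plan creates all three diarylmethane bonds at once. On mechanism it is closed-shell and predictable, an advantage over an untested threefold oxidation. On step economy it is clearly worse, probably by five steps or more.

Alternative 2: The cut is the A5–A6 bond of ring A itself, which would be folded from an open chain.
- **Forward step.** Aqueous KOH would make the A6 carbanion of the β-keto ester end of the triketo ester A5 (methyl 2,6-bis[(4-benzyloxyphenyl)methyl]-9-{5-benzyloxy-2-[(4-benzyloxyphenyl)methyl]phenyl}-3,5,7-trioxononanoate) add to the A5 ketone. Dehydration, ester hydrolysis and loss of CO2 would then give the symmetric resorcinol A4 (4,6-bis(4-benzyloxybenzyl)-5-{2-[5-benzyloxy-2-(4-benzyloxybenzyl)phenyl]ethyl}benzene-1,3-diol).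
- **In favour.** The chain fixes every substituent of ring A before the ring exists, so no aromatic site selectivity is at stake. On positional certainty it is better than the chosen plan. It needs only base and no metal.
- **Against.** A4 has two equivalent hydroxyl groups, so the A1 methyl ether must be made by a statistical mono-methylation. A5 is long to assemble, is open to retro-Claisen cleavage, and can close in other modes (Claisen closure onto the ester, or aldol closures from other carbons). The decarboxylation must start from a hindered quaternary ester.
- **Comparison.** On structure it builds the most complex ring from the least aromatic precursor, which is elegant, but it leaves the ring B benzyl group to separate chemistry. On mechanism it is classical carbonyl chemistry, equal to the chosen plan in plausibility but with more competing pathways. On step economy it is the weakest of the four plans.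

Alternative 3: The cut takes the A4–CH2, A6–CH2 and A5–Cα bonds in one palladium/norbornene relay.
- **Forward step.** Pd(OAc)2, PPh3, norbornene and Cs2CO3 would combine the aryl iodide A7 (1-(benzyloxy)-3-iodo-5-methoxybenzene), two equivalents of the benzyl chloride A8 (1-(benzyloxy)-4-(chloromethyl)benzene) and the styrene A9 (4-(benzyloxy)-1-{[4-(benzyloxy)phenyl]methyl}-2-ethenylbenzene). Two ortho C–H benzylations and an ipso Heck reaction would give the (E)-stilbene A6 (the pentabenzyl ether of the stilbene analogue of the target).
- **In favour.** Three bonds at ring A form in one step from simple pieces, and a single hydrogenation would then saturate the alkene and remove all five benzyl groups. On step economy and on the simplicity of the endgame it is the equal of the chosen plan, and probably better.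
- **Against.** Both ortho C–H bonds of A7 lie between the iodide and a meta oxygen substituent, a pattern in which palladation through the norbornene palladacycle is generally disfavoured. An electron-rich benzyl chloride such as A8 can add to zerovalent palladium on its own, ionise, or be solvolysed by the carbonate base. The ring B benzyl group is not made by the step and must be built into A9 beforehand.
- **Comparison.** On structure both plans form three bonds with no ring, but the chosen plan also covers the ring B benzyl group and starts from a core with no pre-made diarylmethane. On mechanism the relay is a known manifold applied to an unfavourable substitution pattern, whereas the chosen plan is a new extension of a known manifold applied to a favourable one. Neither is clearly safer.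

Key step: step 8

Assumption: 3-hydroxy-5-methoxybenzaldehyde, 3-bromo-4-methylphenol and phenol are taken as purchasable. The target has no stereocentre and its aryl–CH2 bonds rotate freely, so no stereodescriptor is needed.

## Route

Step 1
Reactants: 1 3-hydroxy-5-methoxybenzaldehyde
Product: 2 3-methoxy-5-[tri(propan-2-yl)silyloxy]benzaldehyde
Conditions: iPr3SiCl (1.2 equiv), imidazole (2.5 equiv), DMF, rt
Reagents that add atoms: chlorotri(propan-2-yl)silane, CC(C)[Si](Cl)(C(C)C)C(C)C
Why: Imidazole-promoted O-silylation of a phenol; the formyl group and the methyl ether are inert, and the bulky silyl group is chosen because it later shields A2 and survives mild base and acid.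

Step 2
Reactants: 2 3-methoxy-5-[tri(propan-2-yl)silyloxy]benzaldehyde
Product: 3 2,6-dibromo-3-methoxy-5-[tri(propan-2-yl)silyloxy]benzaldehyde
Conditions: NBS (2.3 equiv), MeCN, 0 °C to 40 °C, dark
Reagents that add atoms: N-bromosuccinimide, O=C1CCC(=O)N1Br
Why: Electrophilic aromatic bromination; each carbon flanking the formyl group is para to one oxygen and ortho to the other, while the carbon between the two oxygens is walled in by OMe and OSi(iPr)3, the pattern by which 3,5-dialkoxybenzaldehydes are known to take bromine at their 2 and 6 positions. Succinimide is the only by-product, so the silyl ether sees no strong acid.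

Step 3
Reactants: 3 2,6-dibromo-3-methoxy-5-[tri(propan-2-yl)silyloxy]benzaldehyde
Product: 4 3-methoxy-2,6-dimethyl-5-[tri(propan-2-yl)silyloxy]benzaldehyde
Conditions: MeB(OH)2 (4 equiv), Pd(OAc)2 (5 mol %), SPhos (10 mol %), K3PO4 (6 equiv), toluene/H2O 20:1, 100 °C
Reagents that add atoms: methylboronic acid, CB(O)O
Why: Double Suzuki–Miyaura methylation; the ortho formyl group speeds oxidative addition and the bulky, electron-rich biaryl phosphine is the standard answer to di-ortho-substituted aryl bromides. The non-enolisable aldehyde and the aryl silyl ether tolerate phosphate in toluene.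

Step 4
Reactants: 4 3-methoxy-2,6-dimethyl-5-[tri(propan-2-yl)silyloxy]benzaldehyde
Product: 5 (3-ethenyl-5-methoxy-2,4-dimethylphenoxy)tri(propan-2-yl)silane
Conditions: Ph3PCH3Br (1.5 equiv), NaN(SiMe3)2 (1.4 equiv), THF, 0 °C to rt
Reagents that add atoms: methyltriphenylphosphonium bromide, C[P+](c1ccccc1)(c1ccccc1)c1ccccc1.[Br-]
Why: Wittig methylenation; the unstabilised ylide is small enough for 2,6-disubstituted benzaldehydes, and the amide base is used in deficit so that no free base reaches the silyl ether.

Step 5
Reactants: 6 3-bromo-4-methylphenol
Product: 7 (3-bromo-4-methylphenoxy)tri(propan-2-yl)silane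
Conditions: iPr3SiCl (1.2 equiv), imidazole (2.5 equiv), DMF, rt
Reagents that add atoms: chlorotri(propan-2-yl)silane, CC(C)[Si](Cl)(C(C)C)C(C)C
Why: Imidazole-promoted O-silylation of a phenol; the aryl bromide and the methyl group are spectators.

Step 6
Reactants: 5 (3-ethenyl-5-methoxy-2,4-dimethylphenoxy)tri(propan-2-yl)silane; 7 (3-bromo-4-methylphenoxy)tri(propan-2-yl)silane
Product: 9 3-[2-(5-hydroxy-2-methylphenyl)ethyl]-5-methoxy-2,4-dimethylphenol bis(triisopropylsilyl) ether, via alkylborane 8 (not isolated)
Conditions: 9-BBN (1.3 equiv), THF, 0 °C to 50 °C; then 7 (1.0 equiv), Pd(dppf)Cl2 (5 mol %), aq. K3PO4 (3 M, 3 equiv), DMF, 60 °C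
Reagents that add atoms: 9-borabicyclo[3.3.1]nonane, B1C2CCCC1CCC2 (its boron fragment is held in 8 and leaves again in the coupling so that 9 keeps only its hydrogen)
Why: Hydroboration followed by B-alkyl Suzuki–Miyaura coupling; the bulky borane adds its boron to the terminal carbon of the twisted, hindered styrene, and the wide-bite-angle ferrocenyl diphosphine favours reductive elimination of the primary alkyl over β-hydride elimination. The bibenzyl forms directly, with no unsaturated intermediate to reduce.

Step 7
Reactants: 10 phenol
Product: 11 phenoxytri(propan-2-yl)silane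
Conditions: iPr3SiCl (1.2 equiv), imidazole (2.5 equiv), DMF, rt
Reagents that add atoms: chlorotri(propan-2-yl)silane, CC(C)[Si](Cl)(C(C)C)C(C)C
Why: Imidazole-promoted O-silylation; the product is a para-selective, fluoride-cleavable phenol equivalent for the key step.

Step 8
Reactants: 9 3-[2-(5-hydroxy-2-methylphenyl)ethyl]-5-methoxy-2,4-dimethylphenol bis(triisopropylsilyl) ether; 11 phenoxytri(propan-2-yl)silane (3 equiv)
Product: 13 3-[2-[5-hydroxy-2-[(4-hydroxyphenyl)methyl]phenyl]ethyl]-2,4-bis[(4-hydroxyphenyl)methyl]-5-methoxyphenol pentakis(triisopropylsilyl) ether, via tris(hexafluoroisopropyl) ether 12 (not isolated)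
Conditions: boron-doped diamond anode, Pt cathode, undivided cell, iPr2NEt (0.1 M), (CF3)2CHOH, constant current, ca. 7 F/mol, rt; current off, then 11 (15 equiv charged, of which 3 equiv are consumed), CF3SO3H (0.3 equiv beyond the amine), (CF3)2CHOH/CH2Cl2, 0 °C to rt
Reagents that add atoms: phenoxytri(propan-2-yl)silane, CC(C)[Si](Oc1ccccc1)(C(C)C)C(C)C (second of the three molecules of 11); phenoxytri(propan-2-yl)silane, CC(C)[Si](Oc1ccccc1)(C(C)C)C(C)C (third of the three molecules of 11); 1,1,1,3,3,3-hexafluoropropan-2-ol, OC(C(F)(F)F)C(F)(F)F (three molecules are held in 12 and leave again in the arylation so that none of its atoms stay in 13)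
Why: Proposed new method: anodic electron transfer from the electron-rich rings (ring A first, then ring B) gives arene radical cations that lose a proton from a methyl group para to an oxygen (A4-CH3 to A1-OMe, A6-CH3 to A3-OSi, B6-CH3 to B3-OSi), and a second electron transfer gives the oxygen-stabilised benzylic cation, which (CF3)2CHOH traps as its ether, so that 6 F/mol would turn 9 into 12 while H2 leaves at the cathode. The electron-withdrawing OCH(CF3)2 group raises the potential of each CH2 it occupies, which should hold every site at the ether level, and the current is switched off before any diarylmethane or any 11 is present, so neither can be oxidised. CF3SO3H then re-ionises the three ethers one after another and each cation is taken by one molecule of 11 through its para carbon in a Friedel–Crafts benzylation, so that three molecules of 11 are built into 13 and three molecules of (CF3)2CHOH are given back. The closest known reaction type is the anodic benzylic C–H etherification of 4-alkoxytoluenes in this solvent followed by acid-triggered arylation, established for one methyl group per molecule; three methyl groups on two linked rings, two of them on one ring, and silyl in place of alkyl ethers, have not been shown. No ring is closed and no stereocentre is formed. Site selectivity among the C–H bonds is needed and is secured by the substrate: both chain CH2 groups are meta to every oxygen and lack the para-oxygen stabilisation that makes the three methyl groups acidic in the radical cation. Chemoselectivity in the arylation is needed too: the oxygen-activated arene carbons of the core that still bear hydrogen are A2, B2 and B4, each next to a bulky OSi(iPr)3 group (attack at B2 would close a seven-membered ring, and B5 is meta to the B3 oxygen and unactivated), so the fivefold excess of 11 per cation, whose ortho carbons are shielded by its own silyl group, should send every cation to an external para carbon.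

Step 9
Reactants: 13 3-[2-[5-hydroxy-2-[(4-hydroxyphenyl)methyl]phenyl]ethyl]-2,4-bis[(4-hydroxyphenyl)methyl]-5-methoxyphenol pentakis(triisopropylsilyl) ether
Product: 14 3-[2-[5-hydroxy-2-[(4-hydroxyphenyl)methyl]phenyl]ethyl]-2,4-bis[(4-hydroxyphenyl)methyl]-5-methoxyphenol
Conditions: Bu4NF (6 equiv), AcOH (6 equiv), THF, 0 °C to rt, Ar
Reagents that add atoms: none
Why: Fluoride-induced cleavage of aryl silyl ethers, driven by the Si–F bond; the methyl ether and the diarylmethane carbons are inert, and the acetic acid buffer keeps the five phenols protonated so that they are not oxidised by air. Any material that lost a silyl group in step 8 converges here.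

## Compound list

1 | 3-hydroxy-5-methoxybenzaldehyde | COc1cc(O)cc(C=O)c1 | starting material
2 | 3-methoxy-5-[tri(propan-2-yl)silyloxy]benzaldehyde | COc1cc(C=O)cc(O[Si](C(C)C)(C(C)C)C(C)C)c1 | intermediate
3 | 2,6-dibromo-3-methoxy-5-[tri(propan-2-yl)silyloxy]benzaldehyde | COc1cc(O[Si](C(C)C)(C(C)C)C(C)C)c(Br)c(C=O)c1Br | intermediate
4 | 3-methoxy-2,6-dimethyl-5-[tri(propan-2-yl)silyloxy]benzaldehyde | COc1cc(O[Si](C(C)C)(C(C)C)C(C)C)c(C)c(C=O)c1C | intermediate
5 | (3-ethenyl-5-methoxy-2,4-dimethylphenoxy)tri(propan-2-yl)silane | COc1cc(O[Si](C(C)C)(C(C)C)C(C)C)c(C)c(C=C)c1C | intermediate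
6 | 3-bromo-4-methylphenol | Cc1ccc(O)cc1Br | starting material
7 | (3-bromo-4-methylphenoxy)tri(propan-2-yl)silane | Cc1ccc(O[Si](C(C)C)(C(C)C)C(C)C)cc1Br | intermediate
8 | 9-{2-[3-methoxy-2,6-dimethyl-5-(triisopropylsilyloxy)phenyl]ethyl}-9-borabicyclo[3.3.1]nonane | COc1cc(O[Si](C(C)C)(C(C)C)C(C)C)c(C)c(CCB2C3CCCC2CCC3)c1C | intermediate
9 | 3-[2-(5-hydroxy-2-methylphenyl)ethyl]-5-methoxy-2,4-dimethylphenol bis(triisopropylsilyl) ether | COc1cc(O[Si](C(C)C)(C(C)C)C(C)C)c(C)c(CCc2cc(O[Si](C(C)C)(C(C)C)C(C)C)ccc2C)c1C | intermediate
10 | phenol | Oc1ccccc1 | starting material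
11 | phenoxytri(propan-2-yl)silane | CC(C)[Si](Oc1ccccc1)(C(C)C)C(C)C | intermediate
12 | compound 9 with each of its three aryl methyl groups (on A4, A6 and B6) turned into CH2OCH(CF3)2 | COc1cc(O[Si](C(C)C)(C(C)C)C(C)C)c(COC(C(F)(F)F)C(F)(F)F)c(CCc2cc(O[Si](C(C)C)(C(C)C)C(C)C)ccc2COC(C(F)(F)F)C(F)(F)F)c1COC(C(F)(F)F)C(F)(F)F | intermediate
13 | 3-[2-[5-hydroxy-2-[(4-hydroxyphenyl)methyl]phenyl]ethyl]-2,4-bis[(4-hydroxyphenyl)methyl]-5-methoxyphenol pentakis(triisopropylsilyl) ether | COc1cc(O[Si](C(C)C)(C(C)C)C(C)C)c(Cc2ccc(O[Si](C(C)C)(C(C)C)C(C)C)cc2)c(CCc2cc(O[Si](C(C)C)(C(C)C)C(C)C)ccc2Cc2ccc(O[Si](C(C)C)(C(C)C)C(C)C)cc2)c1Cc1ccc(O[Si](C(C)C)(C(C)C)C(C)C)cc1 | intermediate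
14 | 3-[2-[5-hydroxy-2-[(4-hydroxyphenyl)methyl]phenyl]ethyl]-2,4-bis[(4-hydroxyphenyl)methyl]-5-methoxyphenol | COc1cc(O)c(Cc2ccc(O)cc2)c(CCc2cc(O)ccc2Cc2ccc(O)cc2)c1Cc1ccc(O)cc1 | target

## Step count and least certain steps

Total step count: 9. Longest linear sequence: 7 steps (steps 1, 2, 3, 4, 6, 8 and 9).

**Step 8 (key step).** The three methyl groups are oxidised at different potentials, ring A first. By the time enough charge has passed for the B6 methyl group, the ring A sites or the free A2 carbon may undergo further oxidation, or the silyl ethers may be lost oxidatively. In the acid stage, ring closure onto B2 or intermolecular attack on the core may compete with capture by 11. The fallback uses known chemistry, sets out from 3 and comes back to the route at 14; it places halogen, not hydrogen, at the three carbons. Wittig methylenation of 3 would give (2,4-dibromo-3-ethenyl-5-methoxyphenoxy)tri(propan-2-yl)silane F1. Purchasable 4-bromo-3-iodophenol would be silylated to (4-bromo-3-iodophenoxy)tri(propan-2-yl)silane F2. Hydroboration of F1 with 9-BBN would give 9-{2-[2,6-dibromo-3-methoxy-5-(triisopropylsilyloxy)phenyl]ethyl}-9-borabicyclo[3.3.1]nonane F3. Coupling of F3 at the C–I bond of F2 (Pd(dppf)Cl2, aq. K3PO4, rt to 40 °C, where iodide reacts well before any bromide) would give the tribromide [2,4-dibromo-3-{2-[2-bromo-5-(triisopropylsilyloxy)phenyl]ethyl}-5-methoxyphenoxy]tri(propan-2-yl)silane F4, with bromine exactly on A4, A6 and B6. Threefold Negishi coupling with [4-(benzyloxy)phenyl]methylzinc chloride F5 (made in the flask from purchasable 1-(benzyloxy)-4-(chloromethyl)benzene A8, Zn dust and LiCl in THF) under Pd(OAc)2/SPhos would give the tris(benzyl) bis(triisopropylsilyl) pentaether of the target F6. Hydrogenolysis (H2, Pd/C) would give the A3,B3-bis(triisopropylsilyl) ether of the target F7, and Bu4NF/AcOH would then give 14.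

**Step 2.** The second bromination may stall because the ring then carries a formyl group and one bromine, and forcing it may erode the preference for the carbon beside the formyl group over A2. The fallback sets out from 2 and comes back at 3; it brominates a more electron-rich ring. NaBH4 in MeOH would give {3-methoxy-5-[tri(propan-2-yl)silyloxy]phenyl}methanol F8. NBS (2.1 equiv, 0 °C) would give {2,6-dibromo-3-methoxy-5-[tri(propan-2-yl)silyloxy]phenyl}methanol F9. MnO2 in CH2Cl2 would then give 3.

**Step 3.** Slow transfer of methyl from boron to a palladium centre flanked on both sides may allow protodebromination after the first coupling, and prolonged heating with base may cost the silyl ether. The fallback sets out from 3 and comes back at 4; it uses a fast, hydroxide-free methyl donor on a masked aldehyde. HC(OMe)3 with catalytic TsOH in MeOH would give [2,4-dibromo-3-(dimethoxymethyl)-5-methoxyphenoxy]tri(propan-2-yl)silane F10. Kumada coupling (MeMgBr, Ni(dppp)Cl2, THF, 60 °C) would give [3-(dimethoxymethyl)-5-methoxy-2,4-dimethylphenoxy]tri(propan-2-yl)silane F11. Brief treatment with 1 M aqueous HCl in THF would then give 4.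

**Step 6.** β-Hydride elimination or protodeboronation of the alkyl group may outrun its transfer to palladium, and hydroboration of the hindered styrene may be incomplete. The fallback sets out from 5 and 7 and comes back at 9; it forms the aryl–alkene bond first. A Heck reaction (Pd(OAc)2, P(o-tolyl)3, Et3N, DMF, 100 °C) would give (E)-1-[3-methoxy-2,6-dimethyl-5-(triisopropylsilyloxy)phenyl]-2-[2-methyl-5-(triisopropylsilyloxy)phenyl]ethene F12. Hydrogenation (H2, Pd/C, EtOAc) would then give 9.

## Further compounds

F1 | step 8 | (2,4-dibromo-3-ethenyl-5-methoxyphenoxy)tri(propan-2-yl)silane | COc1cc(O[Si](C(C)C)(C(C)C)C(C)C)c(Br)c(C=C)c1Br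
F2 | step 8 | (4-bromo-3-iodophenoxy)tri(propan-2-yl)silane | Brc1ccc(O[Si](C(C)C)(C(C)C)C(C)C)cc1I
F3 | step 8 | 9-{2-[2,6-dibromo-3-methoxy-5-(triisopropylsilyloxy)phenyl]ethyl}-9-borabicyclo[3.3.1]nonane | COc1cc(O[Si](C(C)C)(C(C)C)C(C)C)c(Br)c(CCB2C3CCCC2CCC3)c1Br
F4 | step 8 | [2,4-dibromo-3-{2-[2-bromo-5-(triisopropylsilyloxy)phenyl]ethyl}-5-methoxyphenoxy]tri(propan-2-yl)silane | COc1cc(O[Si](C(C)C)(C(C)C)C(C)C)c(Br)c(CCc2cc(O[Si](C(C)C)(C(C)C)C(C)C)ccc2Br)c1Br
F5 | step 8 | [4-(benzyloxy)phenyl]methylzinc chloride | Cl[Zn]Cc1ccc(OCc2ccccc2)cc1
F6 | step 8 | tris(benzyl) bis(triisopropylsilyl) pentaether of the target (benzyl on the three 4-hydroxybenzyl oxygens, silyl on the A3 and B3 oxygens) | COc1cc(O[Si](C(C)C)(C(C)C)C(C)C)c(Cc2ccc(OCc3ccccc3)cc2)c(CCc2cc(O[Si](C(C)C)(C(C)C)C(C)C)ccc2Cc2ccc(OCc3ccccc3)cc2)c1Cc1ccc(OCc2ccccc2)cc1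
F7 | step 8 | A3,B3-bis(triisopropylsilyl) ether of the target | COc1cc(O[Si](C(C)C)(C(C)C)C(C)C)c(Cc2ccc(O)cc2)c(CCc2cc(O[Si](C(C)C)(C(C)C)C(C)C)ccc2Cc2ccc(O)cc2)c1Cc1ccc(O)cc1
F8 | step 2 | {3-methoxy-5-[tri(propan-2-yl)silyloxy]phenyl}methanol | COc1cc(CO)cc(O[Si](C(C)C)(C(C)C)C(C)C)c1
F9 | step 2 | {2,6-dibromo-3-methoxy-5-[tri(propan-2-yl)silyloxy]phenyl}methanol | COc1cc(O[Si](C(C)C)(C(C)C)C(C)C)c(Br)c(CO)c1Br
F10 | step 3 | [2,4-dibromo-3-(dimethoxymethyl)-5-methoxyphenoxy]tri(propan-2-yl)silane | COc1cc(O[Si](C(C)C)(C(C)C)C(C)C)c(Br)c(C(OC)OC)c1Br
F11 | step 3 | [3-(dimethoxymethyl)-5-methoxy-2,4-dimethylphenoxy]tri(propan-2-yl)silane | COc1cc(O[Si](C(C)C)(C(C)C)C(C)C)c(C)c(C(OC)OC)c1C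
F12 | step 6 | (E)-1-[3-methoxy-2,6-dimethyl-5-(triisopropylsilyloxy)phenyl]-2-[2-methyl-5-(triisopropylsilyloxy)phenyl]ethene | COc1cc(O[Si](C(C)C)(C(C)C)C(C)C)c(C)c(/C=C/c2cc(O[Si](C(C)C)(C(C)C)C(C)C)ccc2C)c1C
A1 | alternative 1 | methyl 2-[2-(4-benzyloxybenzoyl)-6-(4-benzyloxybenzyl)-3,5-dimethoxyphenyl]acetate | COC(=O)Cc1c(Cc2ccc(OCc3ccccc3)cc2)c(OC)cc(OC)c1C(=O)c1ccc(OCc2ccccc2)cc1
A2 | alternative 1 | 2-{[4-(benzyloxy)phenyl]methyl}-3,5-dimethoxy-6-(trimethylsilyl)phenyl trifluoromethanesulfonate | COc1cc(OC)c([Si](C)(C)C)c(OS(=O)(=O)C(F)(F)F)c1Cc1ccc(OCc2ccccc2)cc1
A3 | alternative 1 | methyl 3-[4-(benzyloxy)phenyl]-3-oxopropanoate | COC(=O)CC(=O)c1ccc(OCc2ccccc2)cc1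
A4 | alternative 2 | 4,6-bis(4-benzyloxybenzyl)-5-{2-[5-benzyloxy-2-(4-benzyloxybenzyl)phenyl]ethyl}benzene-1,3-diol | Oc1cc(O)c(Cc2ccc(OCc3ccccc3)cc2)c(CCc2cc(OCc3ccccc3)ccc2Cc2ccc(OCc3ccccc3)cc2)c1Cc1ccc(OCc2ccccc2)cc1
A5 | alternative 2 | methyl 2,6-bis[(4-benzyloxyphenyl)methyl]-9-{5-benzyloxy-2-[(4-benzyloxyphenyl)methyl]phenyl}-3,5,7-trioxononanoate | COC(=O)C(Cc1ccc(OCc2ccccc2)cc1)C(=O)CC(=O)C(Cc1ccc(OCc2ccccc2)cc1)C(=O)CCc1cc(OCc2ccccc2)ccc1Cc1ccc(OCc2ccccc2)cc1
A6 | alternative 3 | (E)-stilbene analogue of the target as its pentabenzyl ether | COc1cc(OCc2ccccc2)c(Cc2ccc(OCc3ccccc3)cc2)c(/C=C/c2cc(OCc3ccccc3)ccc2Cc2ccc(OCc3ccccc3)cc2)c1Cc1ccc(OCc2ccccc2)cc1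
A7 | alternative 3 | 1-(benzyloxy)-3-iodo-5-methoxybenzene | COc1cc(I)cc(OCc2ccccc2)c1
A8 | alternative 3 | 1-(benzyloxy)-4-(chloromethyl)benzene | ClCc1ccc(OCc2ccccc2)cc1
A9 | alternative 3 | 4-(benzyloxy)-1-{[4-(benzyloxy)phenyl]methyl}-2-ethenylbenzene | C=Cc1cc(OCc2ccccc2)ccc1Cc1ccc(OCc2ccccc2)cc1
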